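All compound numbers below are those of the steps. Eremophilane numbering is used throughout: ring A is C1–C5 and C10, ring B is C5–C10, C14 is the methyl on C5, C15 the methyl on C4, and β is the face that carries C14.

## The problem

Target 24 is a cis-fused eremophilane with six stereocentres (C3, C4, C5, C7, C9, C10) on a ten-carbon bicycle. Four of them are contiguous on ring A, among them the quaternary C5 flanked by a cis methyl at C4 and a cis hydrogen at C10; none of these can be corrected later, so they have to be set together and in the absolute sense. C7 and C9 flank the C8 ketone and are epimerisable; in the chair–chair conformer that keeps the ring A substituents equatorial, the 7β-isopropenyl and 9β-acyloxy groups are equatorial as well, so ring A can control both. The molecule is fragile: the angelate isomerises to the tiglate under nucleophiles, heat or iodine, the isopropenyl group slips into conjugation with the ketone under base, and the α-acyloxy ketone can epimerise or suffer acyl migration. Two different enoate esters sit on two secondary alcohols, which must be told apart by timing, not by reactivity. The enabling feature is that C4, C5 and C6 with the two cis methyls are the atoms of (E)-2-methylbut-2-enal, while C3, C2, C1 and C10 with the C9 arm are a 1,4-disubstituted butadiene. The C3–C4 and C5–C10 bonds are therefore the two bonds of a Diels–Alder reaction, and the 3α-oxygen (trans to C15, cis to the C9 arm) sits exactly where an E silyl group on the diene terminus would end up.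

## Retrosynthesis

**C7–H.** Target 24 is cut back to the cross-conjugated dienone 23 by removing the hydrogens at C6 and C7. The β,γ-unsaturated ketone is the most fragile part of 24, so it is made last, by a neutral conjugate reduction, instead of being carried through acylations. The forward step must reduce only the enone and protonate the dienolate at C7, not at C12.

**C7–C11.** Dienone 23 is cut at the bond between C7 and the isopropenyl carbon into α-iodoenone 21 and the commercial boronate 22; 21 comes from enone 20 by iodination. The neighbouring choice, aldol reaction with acetone and dehydration, gives the conjugated isopropylidene isomer. Cross-coupling fixes the alkene position.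

**The two C–O bonds of ring A and C3.** Ester 20 is cut to alcohol 17 and angelic acid 18 (activated as mixed anhydride 19), and the C3–O bond of 17 is traced to the C3–Si bond of silane 16. Silicon is a masked hydroxyl that survives organolithium reagents, so C3 needs no protecting group and is revealed only after the senecioate is in place at C9. Retention in the oxidation is all that is asked.

**C6=C7, ring B.** Enone 16 is opened at C6=C7 to keto aldehyde 15, which is the hydrolysis product of enol ether acetal 14. C6 is neopentyl, so an alkylation there is not an option, whereas an aldol condensation onto a non-enolisable aldehyde is. The cis fusion is inherited from the cis C6 and C9 arms on ring A.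

**C8–C9.** Compound 14 is cut between C8 and C9 into aldehyde 9 and 1-ethoxyvinyllithium 12 (from ethyl vinyl ether 10), with the alkoxide 13 acylated at once by senecioyl chloride 11. This brings C7 and C8 as an acetyl anion equivalent and fixes C9–O as the final ester in the same flask. The addition must follow Felkin–Anh control by the quaternary C5.

**Adjustments on ring A.** Aldehyde 9 comes from alcohol 8, silyl ether 7, alkene 6 and aldehyde 5 by oxidation, desilylation, hydrogenation and acetal formation. These steps only exchange which of the two arms is the free aldehyde.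

**C3–C4 and C5–C10, ring A.** Adduct 5 is cut into tiglic aldehyde 4 and dienylsilane 3. Against a diene with an unsubstituted terminus, which would leave C3 as a methylene needing a later allylic oxidation (SeO2) without regio- or facial control, the silyl terminus writes C3 in the same step as C4, C5 and C10. Both precursors are achiral; the forward reaction must be regio-, endo- and enantioselective.

**The diene.** Dienylsilane 3 is cut at C–Si to enyne 2, the silyl ether of commercial enynol 1.

## Roads not taken

**Alternative 1:** The cut is the C5–C6 bond, made by an anionic oxy-Cope rearrangement. The potassium alkoxide of bicyclo[2.2.2]octenol A2 would rearrange to a cis-fused dienolate and, after protonation at C7, give ketal ketone A1.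
- Merits: ring B, the quaternary C5, the cis fusion, the C8 ketone, C9 at ketone level and the isopropenyl group all arrive in one step. In convergence this road is better than the chosen plan.
- Weak points: A1 has a C3=C4 alkene, so C3–O and C4 must be set afterwards. The C9 ketal must become a single carbinol epimer beside a free C8 ketone, which means redox shuffling between adjacent carbonyl carbons. The masked ortho-quinone cycloaddition that would build A2 is not enantioselective. C7 is again set by dienolate protonation, so nothing is gained there.
- Against it the chosen plan sets catalytic absolute control of four ring A centres in one step and an unambiguous C8/C9 oxidation pattern.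

**Alternative 2:** The cut is the biosynthetic one. Aristolochene synthase would turn farnesyl diphosphate A4 into (+)-aristolochene A3 through a cationic cascade with one hydride and one methyl shift.
- Merits: both rings, the cis methyls and the absolute configuration come in a single step. For the hydrocarbon skeleton nothing is shorter.
- Weak points: A3 has no oxygen. C8 is allylic and could be oxidised, but C9 needs oxygen together with a cis reduction of the 9,10-alkene, and C3 is an unactivated methylene with no chemical handle. C7 of A3 is opposite to that of 24, tolerable only because it becomes epimerisable next to the ketone. A4 is a fermentation feedstock, not a shelf reagent.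
- The chosen plan is longer to the skeleton but brings each oxygen in with the carbon that bears it (C9 from the dienol, C3 as silicon, C8 from the acyl anion).

**Alternative 3:** The cut is C7–C8. Under Me2AlCl the aldehyde A6, with a prenyl group on C5, would close ring B by a carbonyl-ene reaction to give homoallylic alcohol A5, which is one oxidation from 24.
- Merits: the isopropenyl group and C7 are created together through a chair transition state, so the dienolate protonation of the chosen plan is avoided. In respect of C7 this road is better.
- Weak points: A6 is an α-acyloxy aldehyde, epimerisable at C9 and chelating toward the aluminium reagent. It needs a one-carbon homologation at C9 and a prenylated, non-commercial dienophile for ring A. The ene step does nothing for the four ring A centres, which would still need a Diels–Alder like the one chosen.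
- The chosen plan sets against it commercial partners for the key step, a C9 centre set by a simple Felkin–Anh addition, and a C7 centre that is the thermodynamically preferred one.

Key step: step 3

Assumption on the catalyst: the facial sense is taken from the two-point binding model for α-substituted enals (formyl C–H···O contact, s-trans enal, one face covered by the cis aryl group), which points to the (R)-prolinol-derived cation for attack on the Cα-Si face of 4. If the adduct proves antipodal, the (S)-catalyst is used.
Assumption on the starting material: (E)-pent-2-en-4-yn-1-ol is bought as the E isomer.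

## Route

Step 1
Reactants: 1 (E)-pent-2-en-4-yn-1-ol
Product: 2 (E)-tert-butyl(pent-2-en-4-yn-1-yloxy)diphenylsilane
Conditions: t-BuPh2SiCl, imidazole, CH2Cl2, 0 °C → rt
Reagents that add atoms: tert-butyl(chloro)diphenylsilane, CC(C)(C)[Si](Cl)(c1ccccc1)c1ccccc1
Why: Standard silyl ether formation; the tert-butyldiphenylsilyl group is chosen because it survives the acidic acetal formation of step 4 and is removed by fluoride without touching the acetal.

Step 2
Reactants: 2 (E)-tert-butyl(pent-2-en-4-yn-1-yloxy)diphenylsilane
Product: 3 tert-butyl{[(2E,4E)-5-(dimethylphenylsilyl)penta-2,4-dien-1-yl]oxy}diphenylsilane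
Conditions: PhMe2SiH, Pt2[(CH2=CHSiMe2)2O]3 (0.5 mol%), P(t-Bu)3, THF, rt
Reagents that add atoms: dimethyl(phenyl)silane, C[SiH](C)c1ccccc1
Why: Platinum-catalysed hydrosilylation of the terminal alkyne; syn addition with silicon at the terminal carbon gives the E vinylsilane and hence the 2E,4E diene, the bulky phosphine suppressing the internal isomer and leaving the existing alkene alone.

Step 3
Reactants: 3 tert-butyl{[(2E,4E)-5-(dimethylphenylsilyl)penta-2,4-dien-1-yl]oxy}diphenylsilane; 4 tiglic aldehyde
Product: 5 (1S,2S,5R,6R)-2-[(tert-butyldiphenylsilyloxy)methyl]-5-(dimethylphenylsilyl)-1,6-dimethylcyclohex-3-ene-1-carbaldehyde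
Conditions: oxazaborolidinium triflimide from (R)-α,α-diphenylprolinol, (o-TolBO)3 and HNTf2 (20 mol%, HNTf2 substoichiometric to boron), CH2Cl2, −78 → −20 °C
Reagents that add atoms: none
Why: The cationic oxazaborolidine binds the formyl oxygen of 4 syn to the formyl hydrogen, holds the enal s-trans and lowers its LUMO, so that diene 3 adds in a concerted but asynchronous [4+2] cycloaddition in which the C3–C4 bond to the enal β-carbon runs ahead of the C5–C10 bond. The closest known reactions are oxazaborolidinium-catalysed Diels–Alder additions of α-substituted enals to acyclic dienes and Lewis acid additions of tiglic aldehyde to 1-substituted butadienes. Ring A closes as a six-membered carbocycle by intermolecular suprafacial–suprafacial union of the two partners. Regiochemistry: the carbon-substituted terminus C10 bonds to the α-carbon (ortho rule) and the silyl-bearing terminus C3 to the β-carbon, where the positive charge developing at C2 is stabilised β to silicon, so both substituents direct the same way. C4 and C5 (cis methyls) copy the E geometry of 4, C3 and C10 (silyl and silyloxymethyl cis) copy the E,E geometry of 3, and the endo position of the catalyst-bound formyl group puts C6 cis to both diene substituents; this endo preference is weaker for α-methyl enals and is the selectivity to watch. The absolute configuration comes from the catalyst, whose aryl group covers one face of the bound enal and leaves the Cα-Si face open to the diene. The step must give one regioisomer, the endo adduct and one enantiomer, secured respectively by the matched directing effects, the two alkene geometries and the catalyst.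

Step 4
Reactants: 5 (1S,2S,5R,6R)-2-[(tert-butyldiphenylsilyloxy)methyl]-5-(dimethylphenylsilyl)-1,6-dimethylcyclohex-3-ene-1-carbaldehyde
Product: 6 dimethyl acetal of 5 (C6 as CH(OMe)2; alkene and the four stereocentres unchanged)
Conditions: HC(OMe)3, MeOH, PPTS (cat.), 40 °C
Reagents that add atoms: trimethyl orthoformate, COC(OC)OC
Why: Acid-catalysed acetal formation masks the non-enolisable C6 aldehyde so that C9 can later be the only aldehyde; the mild acid leaves the silyl ether and the allylsilane intact.

Step 5
Reactants: 6 dimethyl acetal of 5
Product: 7 tert-butyl{[2-(dimethoxymethyl)-4-(dimethylphenylsilyl)-2,3-dimethylcyclohexyl]methoxy}diphenylsilane (stereocentres as in 5)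
Conditions: H2 (1 atm), PtO2, EtOAc, rt
Reagents that add atoms: none
Why: Heterogeneous hydrogenation of the cis-disubstituted ring alkene creates no stereocentre; platinum is used in place of Pd/C to avoid migration of the double bond toward C3, which would put the C3–Si centre at risk.

Step 6
Reactants: 7 tert-butyl{[2-(dimethoxymethyl)-4-(dimethylphenylsilyl)-2,3-dimethylcyclohexyl]methoxy}diphenylsilane
Product: 8 [2-(dimethoxymethyl)-4-(dimethylphenylsilyl)-2,3-dimethylcyclohexyl]methanol (stereocentres as in 5)
Conditions: Bu4NF, THF, 0 °C → rt
Reagents that add atoms: none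
Why: Fluoride cleaves the Si–O bond of the silyl ether; the carbon-bound phenyldimethylsilyl group and the acetal are inert to fluoride under these conditions.

Step 7
Reactants: 8 [2-(dimethoxymethyl)-4-(dimethylphenylsilyl)-2,3-dimethylcyclohexyl]methanol
Product: 9 2-(dimethoxymethyl)-4-(dimethylphenylsilyl)-2,3-dimethylcyclohexane-1-carbaldehyde (stereocentres as in 5; the aldehyde carbon is C9)
Conditions: Dess–Martin periodinane, pyridine, CH2Cl2, 0 °C → rt
Reagents that add atoms: none
Why: Buffered periodinane oxidation of the primary alcohol is non-basic and non-acidic, so the α-stereocentre C10 and the acetal are not disturbed.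

Step 8
Reactants: 9 2-(dimethoxymethyl)-4-(dimethylphenylsilyl)-2,3-dimethylcyclohexane-1-carbaldehyde; 10 ethyl vinyl ether; 11 3-methylbut-2-enoyl chloride
Product: 14 (1R)-1-[2-(dimethoxymethyl)-4-(dimethylphenylsilyl)-2,3-dimethylcyclohexyl]-2-ethoxyprop-2-en-1-yl 3-methylbut-2-enoate, via 1-ethoxyvinyllithium 12 (not isolated), via lithium alkoxide 13 (not isolated)
Conditions: 10, t-BuLi, THF, −78 → 0 °C; then 9, −78 °C; then 11, −78 → 0 °C
Reagents that add atoms: none
Why: α-Lithiation of the enol ether gives an acetyl anion equivalent that adds to the α-branched aldehyde under Felkin–Anh control (attack anti to the quaternary C5, formyl hydrogen beside H10), which should give the 9R alkoxide. O-acylation of the lithium alkoxide by the acid chloride places the senecioate before an α-ketol exists and while C3 is still silicon.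

Step 9
Reactants: 14 (1R)-1-[2-(dimethoxymethyl)-4-(dimethylphenylsilyl)-2,3-dimethylcyclohexyl]-2-ethoxyprop-2-en-1-yl 3-methylbut-2-enoate
Product: 16 3α-(dimethylphenylsilyl)-9β-(3-methylbut-2-enoyloxy)-11,12,13-trinor-10βH-eremophil-6-en-8-one, via keto aldehyde 15 (not isolated)
Conditions: TsOH·H2O (20 mol%), THF–H2O, rt; then PhMe, 80 °C
Reagents that add atoms: water, O
Why: Aqueous acid unmasks the methyl ketone from the enol ether and the C6 aldehyde from the acetal; the methyl-side enol then adds to the non-enolisable aldehyde and water is lost (intramolecular aldol condensation, 6-(enolendo)-exo-trig), closing ring B as the cis-fused enone. C9 is now α to the ketone and can settle in the pseudo-equatorial β configuration that the addition in step 8 already favours.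

Step 10
Reactants: 16 3α-(dimethylphenylsilyl)-9β-(3-methylbut-2-enoyloxy)-11,12,13-trinor-10βH-eremophil-6-en-8-one
Product: 17 3α-hydroxy-9β-(3-methylbut-2-enoyloxy)-11,12,13-trinor-10βH-eremophil-6-en-8-one
Conditions: Hg(OAc)2, AcOOH (32% in AcOH), rt
Reagents that add atoms: peracetic acid, CC(=O)OO
Why: Fleming–Tamao oxidation: ipso-mercuration removes the phenyl group from silicon and the peracid then induces migration of C3 from silicon to oxygen with retention, so the 3α-silyl group becomes the 3α-hydroxyl. Ketones and esters are tolerated, as in the classic use of this oxidation on β-silyl carbonyl compounds, and the electron-poor double bonds of the enone and the senecioate are poor partners for the electrophilic reagents.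

Step 11
Reactants: 17 3α-hydroxy-9β-(3-methylbut-2-enoyloxy)-11,12,13-trinor-10βH-eremophil-6-en-8-one; 18 angelic acid
Product: 20 3α-angeloyloxy-9β-senecioyloxy-11,12,13-trinor-10βH-eremophil-6-en-8-one, via angelic 2,4,6-trichlorobenzoic anhydride 19 (not isolated)
Conditions: 18, 2,4,6-Cl3C6H2COCl, Et3N, PhMe, rt; then 17, PhMe, 70 °C
Reagents that add atoms: none
Why: Yamaguchi esterification through the mixed anhydride, run without a nucleophilic amine catalyst because that is the established way to transfer the angeloyl group without Z to E isomerisation; the equatorial 3α-hydroxyl is acylated while the product is still a robust enone.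

Step 12
Reactants: 20 3α-angeloyloxy-9β-senecioyloxy-11,12,13-trinor-10βH-eremophil-6-en-8-one
Product: 21 7-iodo derivative of 20 (3α-angeloyloxy-7-iodo-9β-senecioyloxy-11,12,13-trinor-10βH-eremophil-6-en-8-one)
Conditions: I2, pyridine–CH2Cl2, rt, dark
Reagents that add atoms: iodine, II
Why: α-Iodination of the enone by conjugate addition of pyridine, iodination of the enolate and elimination; the two enoate esters have no free α-position with an accessible β-carbon and should stay untouched, and exclusion of light guards the angelate.

Step 13
Reactants: 21 7-iodo derivative of 20; 22 isopropenylboronic acid pinacol ester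
Product: 23 3α-angeloyloxy-9β-senecioyloxy-10βH-eremophila-6,11-dien-8-one
Conditions: 22, PdCl2(dppf) (5 mol%), K3PO4, THF–H2O, 40 °C
Reagents that add atoms: none
Why: Suzuki–Miyaura coupling of the α-iodoenone, a very reactive electrophile, with the alkenyl boronate forms C7–C11 and brings in the whole isopropenyl group with its double bond fixed in place.

Step 14
Reactants: 23 3α-angeloyloxy-9β-senecioyloxy-10βH-eremophila-6,11-dien-8-one
Product: 24 (3R,4R,5R,7R,9R,10S)-3-angeloyloxy-9-senecioyloxyeremophil-11-en-8-one (3α-O, 7β-isopropenyl, 9β-O, 10βH; the target)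
Conditions: [(Ph3P)CuH]6, C6H6–THF, degassed H2O, rt
Reagents that add atoms: none
Why: Copper hydride conjugate reduction: hydride adds to C6, the only carbon conjugated to the ketone (the isopropenyl group is cross-conjugated and the hindered enoates react far more slowly), and the copper dienolate is protonated by water at C7, not at C12, which keeps the 11,12-alkene out of conjugation. Protonation on the α face gives the equatorial 7β-isopropenyl group, which is also the more stable epimer because every substituent of the cis-decalin is then equatorial.

## Compound list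

1 | (E)-pent-2-en-4-yn-1-ol | OC/C=C/C#C | starting material
2 | (E)-tert-butyl(pent-2-en-4-yn-1-yloxy)diphenylsilane | C#C/C=C/CO[Si](c1ccccc1)(c1ccccc1)C(C)(C)C | intermediate
3 | tert-butyl{[(2E,4E)-5-(dimethylphenylsilyl)penta-2,4-dien-1-yl]oxy}diphenylsilane | C[Si](C)(c1ccccc1)/C=C/C=C/CO[Si](c1ccccc1)(c1ccccc1)C(C)(C)C | intermediate
4 | tiglic aldehyde, (E)-2-methylbut-2-enal | C/C=C(\C)C=O | starting material
5 | (1S,2S,5R,6R)-2-[(tert-butyldiphenylsilyloxy)methyl]-5-(dimethylphenylsilyl)-1,6-dimethylcyclohex-3-ene-1-carbaldehyde | O=C[C@@]1(C)[C@H](C=C[C@@H]([Si](C)(C)c2ccccc2)[C@@H]1C)CO[Si](c2ccccc2)(c2ccccc2)C(C)(C)C | intermediate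
6 | dimethyl acetal of 5 | COC(OC)[C@@]1(C)[C@H](C=C[C@@H]([Si](C)(C)c2ccccc2)[C@@H]1C)CO[Si](c2ccccc2)(c2ccccc2)C(C)(C)C | intermediate
7 | tert-butyl{[2-(dimethoxymethyl)-4-(dimethylphenylsilyl)-2,3-dimethylcyclohexyl]methoxy}diphenylsilane | COC(OC)[C@@]1(C)[C@H](CC[C@@H]([Si](C)(C)c2ccccc2)[C@@H]1C)CO[Si](c2ccccc2)(c2ccccc2)C(C)(C)C | intermediate
8 | [2-(dimethoxymethyl)-4-(dimethylphenylsilyl)-2,3-dimethylcyclohexyl]methanol | COC(OC)[C@@]1(C)[C@H](CC[C@@H]([Si](C)(C)c2ccccc2)[C@@H]1C)CO | intermediate
9 | 2-(dimethoxymethyl)-4-(dimethylphenylsilyl)-2,3-dimethylcyclohexane-1-carbaldehyde | COC(OC)[C@@]1(C)[C@H](CC[C@@H]([Si](C)(C)c2ccccc2)[C@@H]1C)C=O | intermediate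
10 | ethyl vinyl ether | C=COCC | starting material
11 | 3-methylbut-2-enoyl chloride (senecioyl chloride) | CC(C)=CC(=O)Cl | starting material
12 | 1-ethoxyvinyllithium (not isolated) | [Li]C(=C)OCC | intermediate
13 | lithium (9R)-alkoxide from 9 and 12 (not isolated) | COC(OC)[C@@]1(C)[C@H](CC[C@@H]([Si](C)(C)c2ccccc2)[C@@H]1C)[C@@H](O[Li])C(=C)OCC | intermediate
14 | (1R)-1-[2-(dimethoxymethyl)-4-(dimethylphenylsilyl)-2,3-dimethylcyclohexyl]-2-ethoxyprop-2-en-1-yl 3-methylbut-2-enoate | COC(OC)[C@@]1(C)[C@H](CC[C@@H]([Si](C)(C)c2ccccc2)[C@@H]1C)[C@@H](OC(=O)C=C(C)C)C(=C)OCC | intermediate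
15 | keto aldehyde: C6 aldehyde, C8 methyl ketone, 9R senecioate (not isolated) | O=C[C@@]1(C)[C@H](CC[C@@H]([Si](C)(C)c2ccccc2)[C@@H]1C)[C@@H](OC(=O)C=C(C)C)C(C)=O | intermediate
16 | 3α-(dimethylphenylsilyl)-9β-(3-methylbut-2-enoyloxy)-11,12,13-trinor-10βH-eremophil-6-en-8-one | C1=C[C@@]2(C)[C@H](CC[C@@H]([Si](C)(C)c3ccccc3)[C@@H]2C)[C@@H](OC(=O)C=C(C)C)C1=O | intermediate
17 | 3α-hydroxy-9β-(3-methylbut-2-enoyloxy)-11,12,13-trinor-10βH-eremophil-6-en-8-one | C1=C[C@@]2(C)[C@H](CC[C@@H](O)[C@@H]2C)[C@@H](OC(=O)C=C(C)C)C1=O | intermediate
18 | angelic acid, (Z)-2-methylbut-2-enoic acid | C/C=C(/C)C(=O)O | starting material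
19 | angelic 2,4,6-trichlorobenzoic anhydride (not isolated) | C/C=C(/C)C(=O)OC(=O)c1c(Cl)cc(Cl)cc1Cl | intermediate
20 | 3α-angeloyloxy-9β-senecioyloxy-11,12,13-trinor-10βH-eremophil-6-en-8-one | C1=C[C@@]2(C)[C@H](CC[C@@H](OC(=O)/C(C)=C\C)[C@@H]2C)[C@@H](OC(=O)C=C(C)C)C1=O | intermediate
21 | 3α-angeloyloxy-7-iodo-9β-senecioyloxy-11,12,13-trinor-10βH-eremophil-6-en-8-one | IC1=C[C@@]2(C)[C@H](CC[C@@H](OC(=O)/C(C)=C\C)[C@@H]2C)[C@@H](OC(=O)C=C(C)C)C1=O | intermediate
22 | isopropenylboronic acid pinacol ester | CC(=C)B1OC(C)(C)C(C)(C)O1 | starting material
23 | 3α-angeloyloxy-9β-senecioyloxy-10βH-eremophila-6,11-dien-8-one | C=C(C)C1=C[C@@]2(C)[C@H](CC[C@@H](OC(=O)/C(C)=C\C)[C@@H]2C)[C@@H](OC(=O)C=C(C)C)C1=O | intermediate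
24 | (3R,4R,5R,7R,9R,10S)-3-angeloyloxy-9-senecioyloxyeremophil-11-en-8-one (CNP0375730.2) | C=C(C)[C@H]1C[C@@]2(C)[C@H](CC[C@@H](OC(=O)/C(C)=C\C)[C@@H]2C)[C@@H](OC(=O)C=C(C)C)C1=O | target

## Step count and least certain steps

Total: 14 steps. Longest linear sequence: 14 steps, from 1 to 24; compounds 4, 10, 11, 18 and 22 are bought.

**Step 3 (key step).** Both bond-forming termini are substituted (a methyl on the enal β-carbon, a silyl group on the diene), and they must meet inside a bulky chiral Lewis acid. The likely failures are slow cycloaddition, erosion of the endo preference of the α-methyl enal, and poor facial selectivity; protodesilylation of the dienylsilane by free triflimide is a lesser risk. The fallback gives up catalytic enantiocontrol. Starting from 3 and 4, the small achiral Lewis acid Me2AlCl (CH2Cl2, −78 °C) should give the racemic endo adduct F1. Condensation with (1R,2R)-N,N'-dimethyl-1,2-diphenylethane-1,2-diamine gives two diastereomeric imidazolidines without a new stereocentre, the aminal of 5, F2, and the aminal of its enantiomer, F3. These are separated by chromatography, and mild aqueous acid on F2 returns to the route at 5.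

**Step 14.** The copper dienolate may be protonated from the more exposed β face, giving the C7 epimer, or at C12, moving the double bond into conjugation; hydride delivery to the neopentyl C6 may also be slow. The fallback separates hydride delivery from proton delivery. Starting from 23, 1,4-hydrosilylation with Et3SiH and RhCl(PPh3)3 gives the isolable triethylsilyl dienol ether F4. Its protodesilylation with HF·pyridine at low temperature is then run as a separate operation, in which the proton source can be chosen for α-face delivery at C7, and comes back to the route at 24.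

**Step 10.** The peracid and the mercuric salt may attack the enone or the senecioate (epoxidation, Baeyer–Villiger oxidation) before the silicon is oxidised. The fallback moves the oxidation to a stage without unsaturation and sets out from 7.
- Basic peroxide oxidation of the phenylsilane (t-BuOOH, KH, DMF; then Bu4NF, 70 °C) also removes the silyl ether and gives the 3α,9-diol F5.
- Silylation of both hydroxyls (Et3SiCl, imidazole) gives the bis(triethylsilyl) ether F6.
- Swern oxidation, which converts a primary triethylsilyl ether directly into the aldehyde, gives the 3-O-triethylsilyl aldehyde F7.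
- Addition of 12 and acylation with 11 as in step 8 gives the senecioate enol ether F9 through the lithium alkoxide F8.
- The acid treatment of step 9 also cleaves the triethylsilyl ether and passes through the 3-hydroxy keto aldehyde F10 to come back to the route at 17.

**Step 9.** The aldol closure onto the hindered neopentyl aldehyde may stall at the keto aldehyde, or hot acid may cause acyl migration at the α-acyloxy ketone. The fallback replaces the aldol condensation by a Mukaiyama addition to the acetal and sets out from 14.
- Mild hydrolysis of the enol ether alone (PPTS, wet acetone, 0 °C) gives the methyl ketone acetal F11.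
- Kinetic silylation on the methyl side (LiN(SiMe3)2, Me3SiCl, THF, −78 °C) gives the trimethylsilyl enol ether F12.
- Me3SiOTf (cat.) ionises the acetal and the enol silane closes ring B to the 6-methoxy ketone F13.
- DBU removes methanol and comes back to the route at 16.

## Further compounds

F1 | step 3 | racemic 5 (equal amounts of 5 and its enantiomer) | O=C[C@@]1(C)[C@H](C=C[C@@H]([Si](C)(C)c2ccccc2)[C@@H]1C)CO[Si](c2ccccc2)(c2ccccc2)C(C)(C)C.O=C[C@]1(C)[C@@H](C=C[C@H]([Si](C)(C)c2ccccc2)[C@H]1C)CO[Si](c2ccccc2)(c2ccccc2)C(C)(C)C
F2 | step 3 | (4R,5R)-1,3-dimethyl-4,5-diphenylimidazolidine aminal of 5 | CN1[C@H](c2ccccc2)[C@@H](c2ccccc2)N(C)C1[C@@]1(C)[C@H](C=C[C@@H]([Si](C)(C)c2ccccc2)[C@@H]1C)CO[Si](c2ccccc2)(c2ccccc2)C(C)(C)C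
F3 | step 3 | (4R,5R)-1,3-dimethyl-4,5-diphenylimidazolidine aminal of the enantiomer of 5 | CN1[C@H](c2ccccc2)[C@@H](c2ccccc2)N(C)C1[C@]1(C)[C@@H](C=C[C@H]([Si](C)(C)c2ccccc2)[C@H]1C)CO[Si](c2ccccc2)(c2ccccc2)C(C)(C)C
F4 | step 14 | 3α-angeloyloxy-9β-senecioyloxy-8-(triethylsilyloxy)-10βH-eremophila-7,11-diene | C=C(C)C=1C[C@@]2(C)[C@H](CC[C@@H](OC(=O)/C(C)=C\C)[C@@H]2C)[C@@H](OC(=O)C=C(C)C)C=1O[Si](CC)(CC)CC
F5 | step 10 | 3-(dimethoxymethyl)-4-(hydroxymethyl)-2,3-dimethylcyclohexan-1-ol (3α,9-diol) | COC(OC)[C@@]1(C)[C@H](CC[C@@H](O)[C@@H]1C)CO
F6 | step 10 | bis(triethylsilyl) ether of F5 | COC(OC)[C@@]1(C)[C@H](CC[C@@H](O[Si](CC)(CC)CC)[C@@H]1C)CO[Si](CC)(CC)CC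
F7 | step 10 | 2-(dimethoxymethyl)-2,3-dimethyl-4-(triethylsilyloxy)cyclohexane-1-carbaldehyde | COC(OC)[C@@]1(C)[C@H](CC[C@@H](O[Si](CC)(CC)CC)[C@@H]1C)C=O
F8 | step 10 | lithium (9R)-alkoxide from F7 and 12 | COC(OC)[C@@]1(C)[C@H](CC[C@@H](O[Si](CC)(CC)CC)[C@@H]1C)[C@@H](O[Li])C(=C)OCC
F9 | step 10 | (9R)-senecioate enol ether with 3-O-triethylsilyl group | COC(OC)[C@@]1(C)[C@H](CC[C@@H](O[Si](CC)(CC)CC)[C@@H]1C)[C@@H](OC(=O)C=C(C)C)C(=C)OCC
F10 | step 10 | 3-hydroxy keto aldehyde (C6 aldehyde, C8 methyl ketone, 9R senecioate) | O=C[C@@]1(C)[C@H](CC[C@@H](O)[C@@H]1C)[C@@H](OC(=O)C=C(C)C)C(C)=O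
F11 | step 9 | methyl ketone with intact dimethyl acetal (from 14) | COC(OC)[C@@]1(C)[C@H](CC[C@@H]([Si](C)(C)c2ccccc2)[C@@H]1C)[C@@H](OC(=O)C=C(C)C)C(C)=O
F12 | step 9 | trimethylsilyl enol ether of F11 (methyl side) | COC(OC)[C@@]1(C)[C@H](CC[C@@H]([Si](C)(C)c2ccccc2)[C@@H]1C)[C@@H](OC(=O)C=C(C)C)C(=C)O[Si](C)(C)C
F13 | step 9 | 3α-(dimethylphenylsilyl)-6-methoxy-9β-senecioyloxy-11,12,13-trinor-10βH-eremophilan-8-one (C6 epimers) | C1C(OC)[C@@]2(C)[C@H](CC[C@@H]([Si](C)(C)c3ccccc3)[C@@H]2C)[C@@H](OC(=O)C=C(C)C)C1=O
A1 | alternative 1 | cis-fused 9,9-dimethoxyeremophila-3,11-dien-8-one | C=C(C)[C@H]1C[C@@]2(C)[C@H](CCC=C2C)C(OC)(OC)C1=O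
A2 | alternative 1 | 3,3-dimethoxy-5,6-dimethyl-2-(3-methylbuta-1,3-dien-2-yl)bicyclo[2.2.2]oct-5-en-2-ol (dienyl group syn to the ring alkene) | C=C(C)C(=C)[C@@]1(O)[C@@H]2CC[C@@H](C(C)=C2C)C1(OC)OC
A3 | alternative 2 | (+)-aristolochene | C=C(C)[C@@H]1C[C@@]2(C)C(CCC[C@@H]2C)=CC1
A4 | alternative 2 | (2E,6E)-farnesyl diphosphate | CC(C)=CCC/C(C)=C/CC/C(C)=C/COP(=O)(O)OP(=O)(O)O
A5 | alternative 3 | 8α-hydroxy analogue of 24 (8-dihydro target) | C=C(C)[C@H]1C[C@@]2(C)[C@H](CC[C@@H](OC(=O)/C(C)=C\C)[C@@H]2C)[C@@H](OC(=O)C=C(C)C)[C@@H]1O
A6 | alternative 3 | ring A aldehyde with prenyl group on C5 and the C9 senecioate, C8 as CHO | CC(C)=CC[C@@]1(C)[C@H](CC[C@@H](OC(=O)/C(C)=C\C)[C@@H]1C)[C@@H](OC(=O)C=C(C)C)C=O
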